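## The problem

The target, (4S,5R,10R)-11,14-dihydroxy-12-methoxy-7-oxoabieta-8,11,13-trien-19,20-olide (23), is a trans-fused abietane. Ring C is a hexasubstituted hydroquinone (C11 OH, C12 OMe, C13 isopropyl, C14 OH) fused through C8–C9 to ring B, which carries the C7 ketone. Ring A is bridged by a δ-lactone running from the C19 carbonyl on C4 to the C20 oxymethylene on C10. Three contiguous stereocentres (C4, C5, C10) must be set, two of them quaternary; rings B and C carry none. C4 can control C10, because the lactone can only close between C19 and a C20 group on the same face of ring A. C4 controls C5 poorly, since methyl and ester differ little in size, so C5 needs its own control element. The sensitive groups are the electron-rich hydroquinone (air oxidation), a C7 alcohol next to an electron-rich ring C (loss of water to the 6,7-alkene), alkyl quinones toward base (enolisation through C7–H), and the lactone toward hard nucleophiles. The enabling feature is that ring C is attached to the rest only through C8 and C9. C11–C9 hangs from C10 and C8–C14 hangs from C7, so a 1,7-diyne (C11≡C9 on C10, C8≡C14 on C7) plus a C12≡C13 alkyne bearing the isopropyl group gives rings B and C in one [2+2+2] event, with boron on C11 and C14 standing in for the two hydroxyls.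

## Retrosynthesis

**23 to 20 (redox and protecting-group changes, no skeletal bond cut).** The hydroquinone is unmasked last: 23 comes from triketone 22 by quinone reduction, 22 from alcohol 21, and 21 from silyl ether 20. Keeping ring C at the quinone level until the final step makes it air-stable and prevents a C7 oxygen from ionising. Carrying a free hydroquinone through the C7 oxidation would instead require oxidising an alcohol beside the most oxidisable group in the molecule. The forward steps only need to distinguish a quinone from an aryl ketone.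

**20 to 18 (C12–O bond).** C12 is the one ring C position that the cyclotrimerisation leaves as C–H. In quinone 18 it is the only vinylic hydrogen, so halogen addition–elimination (19) followed by alkoxide displacement (20) reaches it without a regiochemical choice. Bringing the methoxy group in on the alkyne was rejected: an internal alkoxyalkyne would make the insertion hexasubstituted and would leave its orientation uncontrolled. The forward reaction must tolerate the base-sensitive alkyl quinone.

**18 to 16 (C11–O and C14–O bonds).** Both oxygens are traced to C–B bonds in bis-boronate 16. Oxidation of aryl boronates is dependable and places the oxygens exactly where the diyne termini were, which no electrophilic substitution on a preformed arene would do. The hydroquinone 17 is oxidised at once to 18.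

**16 to 14 + 15 (C8–C9, C11–C12, C13–C14; rings B and C).** This is the strategic cut. The alternatives, cutting C7–C8 (acylation) or C9–C10 (arylation), keep a complete hexasubstituted arene as a building block and form only ring B. The [2+2+2] cut removes both rings and every aryl substituent at once, leaving lactone-bridged diyne 14 and commercial 3-methylbut-1-yne (15). The forward reaction must favour cross-cyclotrimerisation over alkyne self-trimerisation and must place the isopropyl carbon next to C14, not C11.

**14 to 10 (C–B bonds, O–Si bond, C7–C8, and the C6–C7 aldehyde).** The boryl groups come off to terminal diyne 13, the silyl group to alcohol 12, and C7–C8 is cut to aldehyde 11 and an ethynyl nucleophile. The aldehyde is traced to the allyl group of 10, which serves as a masked acetaldehyde unit. A propargyl or protected hydroxyethyl chain at C5 would save nothing and would interfere with the earlier enolate chemistry.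

**10 to 8 (C9≡C11).** The C10 alkyne comes from aldehyde 9 by one-carbon homologation, and 9 from primary alcohol 8. Direct electrophilic alkynylation of a C10 aldehyde enolate was considered. It is poorly documented for hindered, fully substituted centres and would leave the C10 configuration to kinetic face selection.

**8 to 4 (lactone C20–O bond and both C10–CH2 bonds).** Lactone 8 is opened to bis(hydroxymethyl) ester 7, in which C10 is not stereogenic. Compound 7 is traced by double hydroxymethylation logic to aldehyde 6, and 6 through enol ether 5 to ketone 4. This makes the C10 configuration a consequence of C4: only the hydroxymethyl group syn to the ester can lactonise. Any alkylation of a C10 enolate would have to select a face. The forward steps are a Wittig homologation and an aldol/crossed Cannizzaro sequence.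

**4 to 1 (C5–C6 and C4–CH3).** The allyl group is removed to enol carbonate 3, which stores the regiochemistry of enolate 2. The C4 methyl group is removed to commercial enone ester 1. Conjugate methylation of a β-alkoxycarbonyl enone is a known catalytic asymmetric reaction and sets the absolute configuration in step 1. Allylation is separated from it, so that a chiral palladium catalyst, not the weakly biased C4 centre, decides the C5 configuration.

## Roads not taken

**Alternative 1:** Enantioselective Robinson annulation on a C20-ester β-tetralone. The cut is at C1–C10 and C4–C5. In the forward step the β-keto ester A1 adds to the vinyl ketone A2 under a chiral catalyst, and the chain condenses onto the C5 ketone to give tricyclic enone A3.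
- Merits: ring C arrives with all four substituents in place, so there is no regiochemical question and no late C12 oxygenation. C10 is set by a well-developed catalytic Michael addition. On these two points it is better than the chosen plan.
- Weak points: A1 is itself a pentasubstituted tetralone that needs a multistep arene synthesis. After A3 the route still needs a stereoselective C4 methylation, reduction of the tetrasubstituted C4=C5 alkene to the trans ring fusion, removal of the C3 ketone, differentiation of the C19 and C20 esters for lactonisation, benzylic oxidation at C7, and selective unmasking of two of three aryl methyl ethers.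
- Comparison: the chosen plan sets against the regiochemical certainty of A3 a convergent ring C assembly from three alkynes, a C7 oxygen present from the start, and no C3 oxygen to remove.

**Alternative 2:** Desymmetrising lactone-tethered Michael addition on a prochiral cyclohexadienone. The cut is at C4–C5. A chiral bifunctional base adds the tethered sulfonyl propanoate of dienone A4 to one enantiotopic enone and gives the cis-fused enone lactone A5.
- Merits: C5, C10 and the lactone are set in one catalytic step from an achiral precursor, and the tether guarantees the syn relation of C19 and C20. This is more economical than steps 1 to 5 of the chosen plan.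
- Weak points: C4 is left as a sulfonyl-bearing mixture, and ring A still has to be closed through C3–C4 with control of that centre. The whole of ring C, with four different substituents, must then be annulated onto the C8=C9 enone of A5, so the hardest part of the target remains open.
- Comparison: the chosen plan pays more steps for the ring A lactone but makes rings B and C, including the arene, in one step.

**Alternative 3:** Podocarpic acid relay with amidyl radical C20 lactonisation. The cut is at O–C20, a C–H functionalisation. Podocarpic acid A6 is elaborated to carboxamide A7. Its N-iodo derivative, on photolysis, transfers a C20 hydrogen to the amidyl radical, and the lactone A8 forms after displacement and hydrolysis.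
- Merits: all three stereocentres and the tricyclic skeleton are bought, and the axial C19 amide is 1,3-diaxial to C20, so the hydrogen transfer is well placed. A8 already has the lactone, the C7 ketone, the C12 methoxy and the C13 isopropyl group. It is shorter and stereochemically safer than the chosen plan up to this point.
- Weak points: A8 lacks both the C11 and the C14 oxygen. C11 lies between the methoxy group and the quaternary C10, and C14 is peri to the ketone. Two arene C–H oxidations on a ring deactivated by the ketone are needed, and these are the least selective steps such a route could contain.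
- Comparison: the chosen plan sets against the short relay that the C11 and C14 oxygens are built in as boron when ring C forms.

Key step: step 12

Remark on the chemistry: C7 is carried as a mixture of both epimers from 12 to 21 because it ends as a ketone, so the SMILES of these compounds leave C7 unassigned. Compound 5 is an E/Z mixture and 6 a mixture of C10 epimers (ring position 3); both converge in step 5.

## Route

Step 1
Reactants: 1 methyl 3-oxocyclohex-1-ene-1-carboxylate
Product: 3 methyl (1S)-1-methyl-3-{[(prop-2-en-1-yloxy)carbonyl]oxy}cyclohex-2-ene-1-carboxylate, via methylzinc enolate 2 (not isolated)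
Conditions: Me2Zn (3 equiv), (CuOTf)2·C6H6 (2.5 mol%), chiral sulfonate-bearing imidazolinium salt as NHC precursor (5 mol%, the enantiomer that gives the 1S adduct), t-BuOMe, −30 °C; then allyl chloroformate, −30 to 0 °C
Reagents that add atoms: dimethylzinc, C[Zn]C; allyl chloroformate, C=CCOC(Cl)=O
Why: Catalytic asymmetric conjugate addition of a dialkylzinc to a β-alkoxycarbonyl cyclic enone forms the C4 quaternary centre, its S configuration being set by the chiral NHC ligand on (CuOTf)2·C6H6. The zinc enolate forms only toward C5 and is O-acylated by the chloroformate, so the enolate regiochemistry is stored in enol carbonate 3.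

Step 2
Reactants: 3 methyl (1S)-1-methyl-3-{[(prop-2-en-1-yloxy)carbonyl]oxy}cyclohex-2-ene-1-carboxylate
Product: 4 methyl (1S,2S)-1-methyl-3-oxo-2-(prop-2-en-1-yl)cyclohexane-1-carboxylate
Conditions: Pd2(dba)3·CHCl3 (2.5 mol%), trans-1,2-bis[2-(diphenylphosphino)benzamido]cyclohexane (5.5 mol%, the enantiomer that gives the 2S ketone), 1,4-dioxane, rt
Reagents that add atoms: none
Why: Decarboxylative asymmetric allylic alkylation (Tsuji–Trost type): zerovalent palladium ionises the allyl carbonate, CO2 is lost, and the regiodefined enolate attacks the π-allyl complex at C5 under neutral conditions that do not equilibrate the enolate. Methyl and ester at C4 differ too little to steer the enolate face, so the chiral diphosphine is relied on to place allyl anti to the C4 methyl group (2S); both ligand antipodes are held ready, and the first run shows which is the appropriate one.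

Step 3
Reactants: 4 methyl (1S,2S)-1-methyl-3-oxo-2-(prop-2-en-1-yl)cyclohexane-1-carboxylate
Product: 5 methyl (1S,2R)-3-(methoxymethylidene)-1-methyl-2-(prop-2-en-1-yl)cyclohexane-1-carboxylate
Conditions: Ph3P(CH2OMe)Cl, KN(SiMe3)2, THF, 0 °C to rt
Reagents that add atoms: (methoxymethyl)triphenylphosphonium chloride, [Cl-].COC[P+](c1ccccc1)(c1ccccc1)c1ccccc1
Why: Wittig methoxymethylenation homologates the C10 ketone by one carbon. The non-stabilised ylide is nucleophilic enough for the α-branched ketone, and excess ylide at 0 °C limits enolisation toward C5.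

Step 4
Reactants: 5 methyl (1S,2R)-3-(methoxymethylidene)-1-methyl-2-(prop-2-en-1-yl)cyclohexane-1-carboxylate
Product: 6 methyl (1S,2R)-3-formyl-1-methyl-2-(prop-2-en-1-yl)cyclohexane-1-carboxylate
Conditions: 2 M HCl, THF, rt
Reagents that add atoms: water, O
Why: Acid hydrolysis of the enol ether gives the homologated aldehyde. The two C10 epimers are not separated because C10 becomes trigonal again in the next step.

Step 5
Reactants: 6 methyl (1S,2R)-3-formyl-1-methyl-2-(prop-2-en-1-yl)cyclohexane-1-carboxylate
Product: 8 (1S,5R,9R)-5-(hydroxymethyl)-1-methyl-9-(prop-2-en-1-yl)-3-oxabicyclo[3.3.1]nonan-2-one, via bis(hydroxymethyl) ester 7 (not isolated)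
Conditions: 37% aq. CH2O (excess), KOH, MeOH, 0 to 45 °C; then p-TsOH·H2O (cat.), toluene, 80 °C
Reagents that add atoms: formaldehyde, C=O
Why: Tollens sequence: crossed aldol of the C10 enolate with formaldehyde, then crossed Cannizzaro reduction, gives diol 7, in which C10 is no longer stereogenic. Only the hydroxymethyl group 1,3-syn to the C4 ester can reach it, so lactonisation to the 3-oxabicyclo[3.3.1]nonan-2-one fixes C10 from C4 whatever the face selectivity of the aldol step.

Step 6
Reactants: 8 (1S,5R,9R)-5-(hydroxymethyl)-1-methyl-9-(prop-2-en-1-yl)-3-oxabicyclo[3.3.1]nonan-2-one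
Product: 9 (1S,5S,9R)-1-methyl-2-oxo-9-(prop-2-en-1-yl)-3-oxabicyclo[3.3.1]nonane-5-carbaldehyde
Conditions: Dess–Martin periodinane, NaHCO3, CH2Cl2, 0 °C to rt
Reagents that add atoms: none
Why: Dess–Martin oxidation of the neopentyl primary alcohol. The aldehyde has no α-hydrogen, so it can neither epimerise nor eliminate the lactone oxygen.

Step 7
Reactants: 9 (1S,5S,9R)-1-methyl-2-oxo-9-(prop-2-en-1-yl)-3-oxabicyclo[3.3.1]nonane-5-carbaldehyde
Product: 10 (1S,5R,9R)-5-ethynyl-1-methyl-9-(prop-2-en-1-yl)-3-oxabicyclo[3.3.1]nonan-2-one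
Conditions: dimethyl (1-diazo-2-oxopropyl)phosphonate, K2CO3, MeOH, 0 °C to rt
Reagents that add atoms: dimethyl (1-diazo-2-oxopropyl)phosphonate, CC(=O)C(=[N+]=[N-])P(=O)(OC)OC
Why: Seyferth–Gilbert homologation with the Ohira–Bestmann reagent converts the hindered aldehyde into the terminal alkyne C9≡C11 under mild carbonate conditions. The bridged lactone, whose carbonyl sits on quaternary C4, tolerates these conditions.

Step 8
Reactants: 10 (1S,5R,9R)-5-ethynyl-1-methyl-9-(prop-2-en-1-yl)-3-oxabicyclo[3.3.1]nonan-2-one
Product: 11 2-[(1S,5R,9R)-5-ethynyl-1-methyl-2-oxo-3-oxabicyclo[3.3.1]nonan-9-yl]acetaldehyde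
Conditions: O3, CH2Cl2, −78 °C (Sudan red 7B as end-point indicator); then PPh3, −78 °C to rt
Reagents that add atoms: ozone, [O-][O+]=O
Why: Ozonolysis cleaves the terminal alkene much faster than the alkyne. Dosing ozone against the dye and reducing the ozonide with PPh3 gives the C7 aldehyde.

Step 9
Reactants: 11 2-[(1S,5R,9R)-5-ethynyl-1-methyl-2-oxo-3-oxabicyclo[3.3.1]nonan-9-yl]acetaldehyde
Product: 12 (1S,5R,9R)-5-ethynyl-9-(2-hydroxybut-3-yn-1-yl)-1-methyl-3-oxabicyclo[3.3.1]nonan-2-one
Conditions: HC≡CMgBr (3 equiv), THF, −20 to 0 °C; aq. NH4Cl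
Reagents that add atoms: ethynylmagnesium bromide, C#C[Mg]Br
Why: 1,2-Addition of the alkynyl Grignard reagent to the aldehyde forms C7–C8. The hindered lactone carbonyl is spared at 0 °C, and both C7 epimers are carried on together.

Step 10
Reactants: 12 (1S,5R,9R)-5-ethynyl-9-(2-hydroxybut-3-yn-1-yl)-1-methyl-3-oxabicyclo[3.3.1]nonan-2-one
Product: 13 (1S,5R,9R)-9-{2-[(tert-butyldimethylsilyl)oxy]but-3-yn-1-yl}-5-ethynyl-1-methyl-3-oxabicyclo[3.3.1]nonan-2-one
Conditions: TBSCl, imidazole, DMF, rt
Reagents that add atoms: tert-butyldimethylsilyl chloride, CC(C)(C)[Si](C)(C)Cl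
Why: Standard silylation of the propargylic alcohol. The silyl ether survives the strong base of the next step and the quinone chemistry, and is removed late with fluoride.

Step 11
Reactants: 13 (1S,5R,9R)-9-{2-[(tert-butyldimethylsilyl)oxy]but-3-yn-1-yl}-5-ethynyl-1-methyl-3-oxabicyclo[3.3.1]nonan-2-one
Product: 14 (1S,5R,9R)-9-{2-[(tert-butyldimethylsilyl)oxy]-4-(4,4,5,5-tetramethyl-1,3,2-dioxaborolan-2-yl)but-3-yn-1-yl}-1-methyl-5-[(4,4,5,5-tetramethyl-1,3,2-dioxaborolan-2-yl)ethynyl]-3-oxabicyclo[3.3.1]nonan-2-one
Conditions: LiN(iPr)2 (2.3 equiv), THF, −78 °C; 2-isopropoxy-4,4,5,5-tetramethyl-1,3,2-dioxaborolane, −78 °C; then HCl in Et2O, −78 °C to rt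
Reagents that add atoms: 2-isopropoxy-4,4,5,5-tetramethyl-1,3,2-dioxaborolane, CC(C)OB1OC(C)(C)C(C)(C)O1
Why: Deprotonation of both terminal alkynes and trapping with the isopropoxy boronate gives alkynyl borate complexes, which collapse to the alkynyl pinacol boronates on anhydrous HCl quench. The amide base is non-nucleophilic and the lactone has no α-hydrogen, so the lactone is left alone.

Step 12
Reactants: 14 (1S,5R,9R)-9-{2-[(tert-butyldimethylsilyl)oxy]-4-(4,4,5,5-tetramethyl-1,3,2-dioxaborolan-2-yl)but-3-yn-1-yl}-1-methyl-5-[(4,4,5,5-tetramethyl-1,3,2-dioxaborolan-2-yl)ethynyl]-3-oxabicyclo[3.3.1]nonan-2-one; 15 3-methylbut-1-yne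
Product: 16 (4S,5R,10R)-7-[(tert-butyldimethylsilyl)oxy]-11,14-bis(4,4,5,5-tetramethyl-1,3,2-dioxaborolan-2-yl)abieta-8,11,13-trien-19,20-olide
Conditions: Cp*RuCl(cod) (10 mol%), 15 (5 equiv), ClCH2CH2Cl, rt to 50 °C, sealed tube
Reagents that add atoms: none
Why: This is a formal [2+2+2] cycloaddition; the closest known reaction type is the Cp*RuCl(cod)-catalysed cyclotrimerisation of α,ω-diynes with terminal alkynes, which tolerates alkynylboronates. After loss of cyclooctadiene the Cp*RuCl fragment binds both boryl alkynes of 14 and couples them oxidatively to a ruthenacyclopentatriene; this forms C8–C9 and closes ring B, the mode of closure being intramolecular coupling of the two alkyne carbons held by the four-atom C10–C5–C6–C7 tether. Insertion of 15 into one ruthenium–carbon bond gives a ruthenacycloheptatetraene, and reductive elimination forms C11–C12 and C13–C14 and closes ring C as the benzene ring. No stereocentre is created: C4, C5 and C10 are spectators and C7 stays an epimeric mixture. Two selectivities are needed. Cross-reaction over self-trimerisation of 15 is secured by the tether, which makes the diyne coupling intramolecular, and by the substituted, hindered diyne alkynes, which do not pair between molecules. The orientation of 15 is set by sterics, since the isopropyl-bearing carbon bonds to the less hindered α-carbon of the ruthenacycle. C11 is flanked by quaternary C10 with its C1 and C20 methylene groups, whereas C14 is flanked only by C7–H with the silyloxy group pseudoaxial, so the isopropyl group should end at C13.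

Step 13
Reactants: 16 (4S,5R,10R)-7-[(tert-butyldimethylsilyl)oxy]-11,14-bis(4,4,5,5-tetramethyl-1,3,2-dioxaborolan-2-yl)abieta-8,11,13-trien-19,20-olide
Product: 18 (4S,5R,10R)-7-[(tert-butyldimethylsilyl)oxy]-11,14-dioxoabieta-8,12-dien-19,20-olide, via 11,14-hydroquinone 17 (not isolated)
Conditions: KHSO5 (as Oxone), NaHCO3, acetone/H2O, 0 °C; then Ag2O, MgSO4, Et2O, rt
Reagents that add atoms: potassium peroxymonosulfate, [K+].[O-]S(=O)(=O)OO
Why: Oxidative C–B to C–O conversion of both aryl boronates (1,2-aryl shift from boron to peroxide oxygen) gives the 11,14-hydroquinone. This is oxidised at once to the quinone, so the air-sensitive hydroquinone is never handled.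

Step 14
Reactants: 18 (4S,5R,10R)-7-[(tert-butyldimethylsilyl)oxy]-11,14-dioxoabieta-8,12-dien-19,20-olide
Product: 19 (4S,5R,10R)-12-bromo-7-[(tert-butyldimethylsilyl)oxy]-11,14-dioxoabieta-8,12-dien-19,20-olide
Conditions: Br2 (1.05 equiv), NaOAc, AcOH/CH2Cl2, 0 °C to rt, in the dark
Reagents that add atoms: bromine, BrBr
Why: Bromine adds to the only trisubstituted quinone double bond (C12=C13) and HBr is lost, the classical halogenation of an alkyl quinone. Acetate buffers the HBr and so protects the silyl ether.

Step 15
Reactants: 19 (4S,5R,10R)-12-bromo-7-[(tert-butyldimethylsilyl)oxy]-11,14-dioxoabieta-8,12-dien-19,20-olide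
Product: 20 (4S,5R,10R)-7-[(tert-butyldimethylsilyl)oxy]-12-methoxy-11,14-dioxoabieta-8,12-dien-19,20-olide
Conditions: NaOMe (1.1 equiv), MeOH/THF, −20 to 0 °C
Reagents that add atoms: sodium methoxide, [Na+].[O-]C
Why: Addition–elimination of methoxide at C12 of the bromoquinone, the standard route to methoxyquinones. Low temperature and one equivalent of base limit deprotonation at C7 and attack on the lactone.

Step 16
Reactants: 20 (4S,5R,10R)-7-[(tert-butyldimethylsilyl)oxy]-12-methoxy-11,14-dioxoabieta-8,12-dien-19,20-olide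
Product: 21 (4S,5R,10R)-7-hydroxy-12-methoxy-11,14-dioxoabieta-8,12-dien-19,20-olide
Conditions: HF·pyridine, pyridine, THF, 0 °C to rt
Reagents that add atoms: none
Why: Fluoride cleavage of the silyl ether under buffered, mildly acidic conditions. Basic fluoride is avoided because it would enolise the quinone through C7–H.

Step 17
Reactants: 21 (4S,5R,10R)-7-hydroxy-12-methoxy-11,14-dioxoabieta-8,12-dien-19,20-olide
Product: 22 (4S,5R,10R)-12-methoxy-7,11,14-trioxoabieta-8,12-dien-19,20-olide
Conditions: Dess–Martin periodinane, CH2Cl2, rt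
Reagents that add atoms: none
Why: Dess–Martin oxidation of the secondary alcohol beside the quinone ring installs the C7 ketone and removes the unassigned C7 centre.

Step 18
Reactants: 22 (4S,5R,10R)-12-methoxy-7,11,14-trioxoabieta-8,12-dien-19,20-olide
Product: 23 (4S,5R,10R)-11,14-dihydroxy-12-methoxy-7-oxoabieta-8,11,13-trien-19,20-olide
Conditions: Na2S2O4, EtOAc/H2O, rt, under argon
Reagents that add atoms: none
Why: Dithionite reduces the quinone to the hydroquinone and leaves the aryl ketone and the lactone untouched. The product is stabilised by the hydrogen bond from the C14 hydroxyl to the C7 carbonyl.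

## Compound list

1 | methyl 3-oxocyclohex-1-ene-1-carboxylate | COC(=O)C1=CC(=O)CCC1 | starting material
2 | methylzinc enolate of methyl (1S)-1-methyl-3-oxocyclohexane-1-carboxylate (enolate toward C2) | C[Zn]OC1=C[C@@](C)(C(=O)OC)CCC1 | intermediate (not isolated)
3 | methyl (1S)-1-methyl-3-{[(prop-2-en-1-yloxy)carbonyl]oxy}cyclohex-2-ene-1-carboxylate | C=CCOC(=O)OC1=C[C@@](C)(C(=O)OC)CCC1 | intermediate
4 | methyl (1S,2S)-1-methyl-3-oxo-2-(prop-2-en-1-yl)cyclohexane-1-carboxylate (allyl trans to methyl) | C=CC[C@@H]1C(=O)CCC[C@]1(C)C(=O)OC | intermediate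
5 | methyl (1S,2R)-3-(methoxymethylidene)-1-methyl-2-(prop-2-en-1-yl)cyclohexane-1-carboxylate (E/Z mixture) | C=CC[C@@H]1C(=COC)CCC[C@]1(C)C(=O)OC | intermediate
6 | methyl (1S,2R)-3-formyl-1-methyl-2-(prop-2-en-1-yl)cyclohexane-1-carboxylate (both C3 epimers) | C=CC[C@@H]1C(C=O)CCC[C@]1(C)C(=O)OC | intermediate
7 | methyl (1S,2R)-3,3-bis(hydroxymethyl)-1-methyl-2-(prop-2-en-1-yl)cyclohexane-1-carboxylate | C=CC[C@@H]1C(CO)(CO)CCC[C@]1(C)C(=O)OC | intermediate (not isolated)
8 | (1S,5R,9R)-5-(hydroxymethyl)-1-methyl-9-(prop-2-en-1-yl)-3-oxabicyclo[3.3.1]nonan-2-one (allyl on the lactone side of the one-carbon bridge) | C=CC[C@@H]1[C@@]2(CO)CCC[C@]1(C)C(=O)OC2 | intermediate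
9 | (1S,5S,9R)-1-methyl-2-oxo-9-(prop-2-en-1-yl)-3-oxabicyclo[3.3.1]nonane-5-carbaldehyde | C=CC[C@@H]1[C@@]2(C=O)CCC[C@]1(C)C(=O)OC2 | intermediate
10 | (1S,5R,9R)-5-ethynyl-1-methyl-9-(prop-2-en-1-yl)-3-oxabicyclo[3.3.1]nonan-2-one | C=CC[C@@H]1[C@@]2(C#C)CCC[C@]1(C)C(=O)OC2 | intermediate
11 | 2-[(1S,5R,9R)-5-ethynyl-1-methyl-2-oxo-3-oxabicyclo[3.3.1]nonan-9-yl]acetaldehyde | O=CC[C@@H]1[C@@]2(C#C)CCC[C@]1(C)C(=O)OC2 | intermediate
12 | (1S,5R,9R)-5-ethynyl-9-(2-hydroxybut-3-yn-1-yl)-1-methyl-3-oxabicyclo[3.3.1]nonan-2-one (both carbinol epimers) | C#CC(O)C[C@@H]1[C@@]2(C#C)CCC[C@]1(C)C(=O)OC2 | intermediate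
13 | (1S,5R,9R)-9-{2-[(tert-butyldimethylsilyl)oxy]but-3-yn-1-yl}-5-ethynyl-1-methyl-3-oxabicyclo[3.3.1]nonan-2-one | C#CC(O[Si](C)(C)C(C)(C)C)C[C@@H]1[C@@]2(C#C)CCC[C@]1(C)C(=O)OC2 | intermediate
14 | (1S,5R,9R)-9-{2-[(tert-butyldimethylsilyl)oxy]-4-(4,4,5,5-tetramethyl-1,3,2-dioxaborolan-2-yl)but-3-yn-1-yl}-1-methyl-5-[(4,4,5,5-tetramethyl-1,3,2-dioxaborolan-2-yl)ethynyl]-3-oxabicyclo[3.3.1]nonan-2-one | CC(C)(C)[Si](C)(C)OC(C#CB1OC(C)(C)C(C)(C)O1)C[C@@H]2[C@@]3(C#CB4OC(C)(C)C(C)(C)O4)CCC[C@]2(C)C(=O)OC3 | intermediate
15 | 3-methylbut-1-yne | CC(C)C#C | starting material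
16 | (4S,5R,10R)-7-[(tert-butyldimethylsilyl)oxy]-11,14-bis(4,4,5,5-tetramethyl-1,3,2-dioxaborolan-2-yl)abieta-8,11,13-trien-19,20-olide | CC(C)c1cc(B2OC(C)(C)C(C)(C)O2)c3c(c1B4OC(C)(C)C(C)(C)O4)C(O[Si](C)(C)C(C)(C)C)C[C@@H]5[C@]36CCC[C@]5(C)C(=O)OC6 | intermediate
17 | (4S,5R,10R)-7-[(tert-butyldimethylsilyl)oxy]-11,14-dihydroxyabieta-8,11,13-trien-19,20-olide | CC(C)c1cc(O)c2c(c1O)C(O[Si](C)(C)C(C)(C)C)C[C@@H]1[C@]23CCC[C@]1(C)C(=O)OC3 | intermediate (not isolated)
18 | (4S,5R,10R)-7-[(tert-butyldimethylsilyl)oxy]-11,14-dioxoabieta-8,12-dien-19,20-olide | CC(C)C1=CC(=O)C2=C(C1=O)C(O[Si](C)(C)C(C)(C)C)C[C@@H]1[C@]23CCC[C@]1(C)C(=O)OC3 | intermediate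
19 | (4S,5R,10R)-12-bromo-7-[(tert-butyldimethylsilyl)oxy]-11,14-dioxoabieta-8,12-dien-19,20-olide | CC(C)C1=C(Br)C(=O)C2=C(C1=O)C(O[Si](C)(C)C(C)(C)C)C[C@@H]1[C@]23CCC[C@]1(C)C(=O)OC3 | intermediate
20 | (4S,5R,10R)-7-[(tert-butyldimethylsilyl)oxy]-12-methoxy-11,14-dioxoabieta-8,12-dien-19,20-olide | CC(C)C1=C(OC)C(=O)C2=C(C1=O)C(O[Si](C)(C)C(C)(C)C)C[C@@H]1[C@]23CCC[C@]1(C)C(=O)OC3 | intermediate
21 | (4S,5R,10R)-7-hydroxy-12-methoxy-11,14-dioxoabieta-8,12-dien-19,20-olide | CC(C)C1=C(OC)C(=O)C2=C(C1=O)C(O)C[C@@H]1[C@]23CCC[C@]1(C)C(=O)OC3 | intermediate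
22 | (4S,5R,10R)-12-methoxy-7,11,14-trioxoabieta-8,12-dien-19,20-olide | CC(C)C1=C(OC)C(=O)C2=C(C1=O)C(=O)C[C@@H]1[C@]23CCC[C@]1(C)C(=O)OC3 | intermediate
23 | (4S,5R,10R)-11,14-dihydroxy-12-methoxy-7-oxoabieta-8,11,13-trien-19,20-olide | COc1c(O)c2c(c(O)c1C(C)C)C(=O)C[C@@H]1[C@]23CCC[C@]1(C)C(=O)OC3 | target

## Step count and risks

Total step count: 18. Longest linear sequence: 18 steps (1 to 23); 15 is purchased.

**Step 12 (key step).** The most likely failure is poor orientation of the alkyne during insertion. Both ruthenacycle α-carbons carry the same boryl group, so only the remote difference between quaternary C10 and C7 discriminates. Slow turnover is also possible, because both diyne alkynes are substituted, and protodeborylation could compete.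

The fallback differentiates the two termini, so that the established preference of the alkyne substituent to avoid a substituted diyne terminus decides the orientation.
- Alkyne 10 is silylated (LiN(iPr)2, Me3SiCl) to (1S,5R,9R)-1-methyl-9-(prop-2-en-1-yl)-5-[(trimethylsilyl)ethynyl]-3-oxabicyclo[3.3.1]nonan-2-one F1.
- F1 is ozonised to the aldehyde 2-{(1S,5R,9R)-1-methyl-2-oxo-5-[(trimethylsilyl)ethynyl]-3-oxabicyclo[3.3.1]nonan-9-yl}acetaldehyde F2.
- HC≡CMgBr adds to give the propargylic alcohol (1S,5R,9R)-9-(2-hydroxybut-3-yn-1-yl)-1-methyl-5-[(trimethylsilyl)ethynyl]-3-oxabicyclo[3.3.1]nonan-2-one F3, which is silylated with TBSCl to the diyne (1S,5R,9R)-9-{2-[(tert-butyldimethylsilyl)oxy]but-3-yn-1-yl}-1-methyl-5-[(trimethylsilyl)ethynyl]-3-oxabicyclo[3.3.1]nonan-2-one F4. F4 has silicon on C11 and hydrogen on C14.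
- Cp*RuCl(cod) with 15 should give (4S,5R,10R)-7-[(tert-butyldimethylsilyl)oxy]-11-(trimethylsilyl)abieta-8,11,13-trien-19,20-olide F5.
- Ipso-iododesilylation with ICl gives the 11-iodide (4S,5R,10R)-7-[(tert-butyldimethylsilyl)oxy]-11-iodoabieta-8,11,13-trien-19,20-olide F6.
- Miyaura borylation (PdCl2(dppf), bis(pinacolato)diboron, KOAc) gives the 11-boronate (4S,5R,10R)-7-[(tert-butyldimethylsilyl)oxy]-11-(4,4,5,5-tetramethyl-1,3,2-dioxaborolan-2-yl)abieta-8,11,13-trien-19,20-olide F7.
- KHSO5 oxidation gives the phenol (4S,5R,10R)-7-[(tert-butyldimethylsilyl)oxy]-11-hydroxyabieta-8,11,13-trien-19,20-olide F8.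
- Teuber oxidation of this para-unsubstituted phenol with K2[ON(SO3)2] returns to the route at quinone 18.

**Step 2.** The risk is poor facial selectivity at C5 if the ligand and the C4 centre are mismatched, and later erosion of the C5 configuration by enolisation during step 3.

The fallback sets C5 first and C4 last.
- Enone 1 undergoes asymmetric conjugate reduction (CuCl, NaOtBu, the p-tol-BINAP enantiomer that gives the 1R ester, polymethylhydrosiloxane). The silyl enol ether is allylated in the same flask (allyl bromide, Bu4N[Ph3SiF2]) to the trans keto ester methyl (1R,2S)-3-oxo-2-(prop-2-en-1-yl)cyclohexane-1-carboxylate F9.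
- Wittig methoxymethylenation gives methyl (1R,2S)-3-(methoxymethylidene)-2-(prop-2-en-1-yl)cyclohexane-1-carboxylate F10.
- Ester enolate methylation (LiN(iPr)2, MeI) gives 5. Allylic strain from both exocyclic double bonds holds the allyl group axial, so the methyl group enters anti to it.

**Step 5.** The risks are retro-aldol loss of formaldehyde before hydride transfer at the hindered aldehyde, formal (acetal) formation from the diol with excess formaldehyde, and ester hydrolysis.

The fallback separates the two events. Pyrrolidine-catalysed α-hydroxymethylation of 6 with aqueous formaldehyde gives the hydroxy aldehyde methyl (1S,2R)-3-formyl-3-(hydroxymethyl)-1-methyl-2-(prop-2-en-1-yl)cyclohexane-1-carboxylate F11 as an epimer mixture. NaBH4 reduction gives 7, and acid lactonisation (p-TsOH, toluene) rejoins the route at 8.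

**Step 15.** The risk is deprotonation at C7 (γ to the C11 carbonyl) by methoxide, leading to quinone methide tautomers, silyl migration or dimerisation, and ring opening of the lactone.

The fallback avoids the strong base.
- Weitz–Scheffer epoxidation of 18 (H2O2, Na2CO3) gives the 12,13-epoxide (4S,5R,10R)-7-[(tert-butyldimethylsilyl)oxy]-12,13-epoxy-11,14-dioxoabiet-8-en-19,20-olide F12.
- Acid-mediated isomerisation (p-TsOH, CH2Cl2) gives the hydroxyquinone (4S,5R,10R)-7-[(tert-butyldimethylsilyl)oxy]-12-hydroxy-11,14-dioxoabieta-8,12-dien-19,20-olide F13.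
- O-methylation of this acidic hydroxyl with trimethylsilyldiazomethane in MeOH/toluene returns to the route at 20.

## Further compounds

F1 | step 12 | (1S,5R,9R)-1-methyl-9-(prop-2-en-1-yl)-5-[(trimethylsilyl)ethynyl]-3-oxabicyclo[3.3.1]nonan-2-one | C=CC[C@@H]1[C@@]2(C#C[Si](C)(C)C)CCC[C@]1(C)C(=O)OC2
F2 | step 12 | 2-{(1S,5R,9R)-1-methyl-2-oxo-5-[(trimethylsilyl)ethynyl]-3-oxabicyclo[3.3.1]nonan-9-yl}acetaldehyde | O=CC[C@@H]1[C@@]2(C#C[Si](C)(C)C)CCC[C@]1(C)C(=O)OC2
F3 | step 12 | (1S,5R,9R)-9-(2-hydroxybut-3-yn-1-yl)-1-methyl-5-[(trimethylsilyl)ethynyl]-3-oxabicyclo[3.3.1]nonan-2-one | C#CC(O)C[C@@H]1[C@@]2(C#C[Si](C)(C)C)CCC[C@]1(C)C(=O)OC2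
F4 | step 12 | (1S,5R,9R)-9-{2-[(tert-butyldimethylsilyl)oxy]but-3-yn-1-yl}-1-methyl-5-[(trimethylsilyl)ethynyl]-3-oxabicyclo[3.3.1]nonan-2-one | C#CC(O[Si](C)(C)C(C)(C)C)C[C@@H]1[C@@]2(C#C[Si](C)(C)C)CCC[C@]1(C)C(=O)OC2
F5 | step 12 | (4S,5R,10R)-7-[(tert-butyldimethylsilyl)oxy]-11-(trimethylsilyl)abieta-8,11,13-trien-19,20-olide | CC(C)c1cc([Si](C)(C)C)c2c(c1)C(O[Si](C)(C)C(C)(C)C)C[C@@H]1[C@]23CCC[C@]1(C)C(=O)OC3
F6 | step 12 | (4S,5R,10R)-7-[(tert-butyldimethylsilyl)oxy]-11-iodoabieta-8,11,13-trien-19,20-olide | CC(C)c1cc(I)c2c(c1)C(O[Si](C)(C)C(C)(C)C)C[C@@H]1[C@]23CCC[C@]1(C)C(=O)OC3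
F7 | step 12 | (4S,5R,10R)-7-[(tert-butyldimethylsilyl)oxy]-11-(4,4,5,5-tetramethyl-1,3,2-dioxaborolan-2-yl)abieta-8,11,13-trien-19,20-olide | CC(C)c1cc(B4OC(C)(C)C(C)(C)O4)c2c(c1)C(O[Si](C)(C)C(C)(C)C)C[C@@H]1[C@]23CCC[C@]1(C)C(=O)OC3
F8 | step 12 | (4S,5R,10R)-7-[(tert-butyldimethylsilyl)oxy]-11-hydroxyabieta-8,11,13-trien-19,20-olide | CC(C)c1cc(O)c2c(c1)C(O[Si](C)(C)C(C)(C)C)C[C@@H]1[C@]23CCC[C@]1(C)C(=O)OC3
F9 | step 2 | methyl (1R,2S)-3-oxo-2-(prop-2-en-1-yl)cyclohexane-1-carboxylate | C=CC[C@@H]1C(=O)CCC[C@H]1C(=O)OC
F10 | step 2 | methyl (1R,2S)-3-(methoxymethylidene)-2-(prop-2-en-1-yl)cyclohexane-1-carboxylate | C=CC[C@@H]1C(=COC)CCC[C@H]1C(=O)OC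
F11 | step 5 | methyl (1S,2R)-3-formyl-3-(hydroxymethyl)-1-methyl-2-(prop-2-en-1-yl)cyclohexane-1-carboxylate | C=CC[C@@H]1C(C=O)(CO)CCC[C@]1(C)C(=O)OC
F12 | step 15 | (4S,5R,10R)-7-[(tert-butyldimethylsilyl)oxy]-12,13-epoxy-11,14-dioxoabiet-8-en-19,20-olide | CC(C)C12OC1C(=O)C1=C(C2=O)C(O[Si](C)(C)C(C)(C)C)C[C@@H]2[C@]13CCC[C@]2(C)C(=O)OC3
F13 | step 15 | (4S,5R,10R)-7-[(tert-butyldimethylsilyl)oxy]-12-hydroxy-11,14-dioxoabieta-8,12-dien-19,20-olide | CC(C)C1=C(O)C(=O)C2=C(C1=O)C(O[Si](C)(C)C(C)(C)C)C[C@@H]1[C@]23CCC[C@]1(C)C(=O)OC3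
A1 | alternative 1 | methyl 5,7,8-trimethoxy-2-oxo-6-(propan-2-yl)-1,2,3,4-tetrahydronaphthalene-1-carboxylate | COC(=O)C1C(=O)CCc2c1c(OC)c(OC)c(C(C)C)c2OC
A2 | alternative 1 | tert-butyl 3-oxopent-4-enoate | C=CC(=O)CC(=O)OC(C)(C)C
A3 | alternative 1 | 19-tert-butyl 20-methyl 11,12,14-trimethoxy-3-oxo-18-norabieta-4,8,11,13-tetraene-19,20-dioate, C10 configured as in 23 | COc1c(OC)c2c(c(OC)c1C(C)C)CCC3=C(C(=O)OC(C)(C)C)C(=O)CC[C@]23C(=O)OC
A4 | alternative 2 | [1-(3-{[tert-butyl(dimethyl)silyl]oxy}propyl)-4-oxocyclohexa-2,5-dien-1-yl]methyl 2-(phenylsulfonyl)propanoate | O=C1C=CC(CCCO[Si](C)(C)C(C)(C)C)(COC(=O)C(C)S(=O)(=O)c2ccccc2)C=C1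
A5 | alternative 2 | cis-fused ring B enone δ-lactone with C10 and C5 set and the sulfonyl-bearing C4 unassigned | O=C1C=C[C@]2(CCCO[Si](C)(C)C(C)(C)C)COC(=O)C(C)(S(=O)(=O)c3ccccc3)[C@@H]2C1
A6 | alternative 3 | podocarpic acid, 12-hydroxypodocarpa-8,11,13-trien-19-oic acid | Oc1cc2c(cc1)CC[C@@H]1[C@]2(C)CCC[C@]1(C)C(=O)O
A7 | alternative 3 | 12-methoxy-7-oxoabieta-8,11,13-trien-19-amide | COc1cc2c(cc1C(C)C)C(=O)C[C@@H]1[C@]2(C)CCC[C@]1(C)C(N)=O
A8 | alternative 3 | 12-methoxy-7-oxoabieta-8,11,13-trien-19,20-olide | COc1cc2c(cc1C(C)C)C(=O)C[C@@H]1[C@]23CCC[C@]1(C)C(=O)OC3
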